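## The problem

Atoms are numbered by their position in the line notation of target 30 (C1 is the methyl on C2; O16, O20, O26 and O34 are the oxygens). Target 30 joins a cis-fused decalin (ring A: C2–C7; ring B: C5, C6, C27, C30, C31, C32) through an (E)-configured exocyclic C7=C8 bond and the C9 methylene to a cyclohexane (ring C: C10, C11, C21–C24) that is trans-fused to a 2,2-dimethyloxepan-3-one (ring D: O20, C17, C15, C14, C13, C11, C21). The eight stereocentres fall into two clusters, C2/C5/C6/C32 and C10/C11/C21/C24, that are too far apart to control one another. Each half must therefore be made enantiopure and the halves joined with control of the alkene geometry. In the right-hand cluster C10 and C24 can be fixed in an open chain and then direct the quaternary C11 and, through it, C21; the C24 methyl is axial and syn to the axial C11 methyl, which a methyl nucleophile adding to a C24 ketone would not deliver. In the left-hand cluster H2, H5 and H6 lie on one face, C2 and C6 are epimerisable while C7 is a ketone, and the C32 methyl is again the axial one. The tertiary alcohols at C24 and C32, the trisubstituted alkene and the C15 ketone next to the oxygen-bearing quaternary C17 limit what can be done late. The enabling feature is that ring D is a 2,2-dimethylfuran-3(2H)-one (O20, C17, C15, C14, C21) with C13 and C11 inserted between C14 and C21: adding a C11=C13 alkene across C21=C14 and then cutting C14–C21 makes ring D, and if the alkene hangs on C21 through C22–C23–C24–C10 the same cycloaddition closes ring C.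

## Retrosynthesis

**C8–C9.** Target 30 is unmasked from its C24 silyl ether 29, which is cut at the sp2–sp3 bond C8–C9 into alkylzinc 28 (from iodide 17) and alkenyl bromide 27. Olefination at C7 would have to form a trisubstituted alkene at the doubly α-branched ketone 26 with no handle on geometry. A C9–C10 enolate allylation would need a C24 ketone after the alkene is in place, and the axial C24 methyl could then be installed only through an epoxide that the alkene would not survive. The cut gives two halves of four stereocentres each; the forward coupling must retain the bromide geometry and tolerate the C15 ketone.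

**Ring D.** Iodide 17 comes from oxepanone 14 by protecting-group changes (15, 16). In 14 the bond C14–C21 is reconnected, which leads back to cyclobutane 12. Closing ring D by etherification would be a 7-endo process competing with smaller rings; in 12 the ring size, the ketone and the gem-dimethyl group are already fixed by a covalent furanone. The forward step must break the alkoxy-donor/carbonyl-acceptor bond and place hydrogen on C21 anti to the C11 methyl.

**Key cut.** Cyclobutane 12 is opened across C11–C21 and C13–C14 to furanone 11. This removes ring C, the cyclobutane and three stereocentres at once; 11 keeps only C10 and C24. The forward photocycloaddition must give the fused (not crossed) adduct and use one face of the alkene.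

**Furanone.** Furanone 11 is cut at O20–C21 (cyclodehydration of diketone 10) and at C14–C21 (aldol of aldehyde 7 with hydroxy ketone 8, then oxidation of 9).

**C10–C11.** Aldehyde 7 comes from silylene 5 by cleavage of the remote alkene, and 5 from diol 4. Diol 4 is cut at C10–C11 into epoxy alcohol 2 and isopropenyl Grignard reagent 3; 2 comes from geraniol 1, which supplies C9, C10 and C21–C25 with the (E)-alkene. Opening at C10 with inversion turns the two epoxide centres into C10 and the complete C24 carbinol. The neighbouring plan, allylation of a C24 aldehyde followed by oxidation and ketalisation, would pass through a racemisable β,γ-unsaturated ketone, would carry a ketal that silyl triflate and silane reduce, and would leave the axial methyl for later.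

**Decalin.** Bromide 27 is cut at C7=C8 to ketone 26 (Wittig). Ketone 26 is traced through 24, 23, 22 and 21 to octalone 20, which is cut at C4–C5 and C6–C7 into enone 18 and isoprene 19 (Diels–Alder). One step gives the cis fusion and the quaternary neighbour; the later steps must oxidise C7, set the axial C32 methyl and set C2.

## Roads not taken

**Alternative 1:** The decalin is cut at C5–C6 and both rings come from a ten-membered ring. A strong base enolises the C7 ketone of epoxy ketone A1 toward C6 and the enolate opens the C5–C32 epoxide transannularly, giving decalone A2, which is the same compound as 26. Its merit is that C5, C6 and C32 are read from one epoxide: the axial C32 methyl comes free, where the chosen route spends steps 14, 16 and 17 on it. Its weak points are the medium ring itself (macrocyclisation, a stereodefined trisubstituted epoxide, the C2 methyl), the need to enolise toward C6 and not C2, and the exposure of an epimerisable cis-decalone to strong base. This road is better at C32. The chosen plan sets against it a six-step access to 26 from two commodity chemicals under non-basic conditions. Alternative 1 says nothing about rings C and D.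

**Alternative 2:** O20–C17, C10–C11 and C24–O are cut in one biomimetic cascade. A Lewis acid activates the terminal epoxide of bis-epoxy carbonate A3; the internal epoxide oxygen attacks C17, the C10=C24 alkene opens the resulting epoxonium ion at C11, and the carbonate carbonyl captures the C24 cation to give cyclic carbonate A4. It sets C10, C11, C21 and C24 and both rings in one step, places the C24 oxygen correctly and is clearly shorter than steps 1–9 to diol 15. In step economy it is the better road. Its weak points are the competition between oxepane and smaller-ring ether formation and between chair and boat closure of ring C, so the tricycle is expected as one component of a mixture. It also needs two enantioselective epoxidations on one polyene and delivers C15 as an alcohol. The chosen plan sets against it that each ring-forming bond is made in a separate step with an isolable intermediate (12), and that the furanone fixes the size and oxidation level of ring D.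

**Alternative 3:** C11–C13 and C9–C10 are cut around a ring C enone. Cuprate A6 adds to C11 of silyloxy enone A5 anti to the C21 silyl ether, and the enolate is allylated at C10 by the π-allyl complex that a zerovalent palladium catalyst forms from vinyl carbonate A7, giving ketone A8 with the C7=C8 alkene. This is the most convergent road: it needs no stereodefined alkenyl halide (step 18 of the chosen route) and sets C10 and C11 by approach control. Its weak points come after A8. Ring D must still be closed by a 7-endo etherification after oxidising one of three trisubstituted alkenes. The C24 methyl would add equatorially, anti to the axial C11 methyl, giving the wrong epimer, and the epoxide detour collides with the alkenes. The alkene geometry rests on the syn/anti preference of the π-allyl complex. The chosen plan is less convergent but settles ring D and C24 before any sensitive alkene exists.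

Key step: step 7

## Route

Assumption: the SeO2 hydroxylation (step 13) is drawn as the C7 epimer with the hydroxyl cis to H6; either epimer serves, because C7 becomes a carbonyl carbon in step 15.

**Step 1**
Reactants: 1 geraniol
Product: 2 (2S,3S)-2,3-epoxygeraniol
Conditions: Ti(OiPr)4 (5 mol%), L-(+)-diethyl tartrate (7 mol%), t-BuOOH, 4 Å MS, CH2Cl2, −20 °C
Reagents that add atoms: tert-butyl hydroperoxide, CC(C)(C)OO
Why: Katsuki–Sharpless asymmetric epoxidation acts only on the allylic alcohol; with the L-(+)-tartrate the (2S,3S)-epoxide forms, which fixes the later C24 centre and leaves the remote alkene untouched.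

**Step 2**
Reactants: 2 (2S,3S)-2,3-epoxygeraniol; 3 isopropenylmagnesium bromide
Product: 4 (2R,3S)-3,7-dimethyl-2-(prop-1-en-2-yl)oct-6-ene-1,3-diol
Conditions: 3 (3.5 equiv), CuI (15 mol%), THF, −30 → 0 °C
Reagents that add atoms: none
Why: Copper-catalysed Grignard opening of a 3,3-disubstituted 2,3-epoxy alcohol takes place at the secondary carbon by SN2 with inversion, the tertiary carbon being blocked. This sets C10 and leaves the C24–O bond intact, so the (E)-alkene of 1 becomes the anti relation of isopropenyl and hydroxyl that ring C needs.

**Step 3**
Reactants: 4 (2R,3S)-diol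
Product: 5 (4S,5R)-2,2-di-tert-butyl-4-methyl-4-(4-methylpent-3-enyl)-5-(prop-1-en-2-yl)-1,3,2-dioxasilinane
Conditions: t-Bu2Si(OTf)2, 2,6-lutidine, CH2Cl2, 0 °C → rt
Reagents that add atoms: di-tert-butylsilyl bis(trifluoromethanesulfonate), CC(C)(C)[Si](OS(=O)(=O)C(F)(F)F)(OS(=O)(=O)C(F)(F)F)C(C)(C)C
Why: Silylene protection of the 1,3-diol gives one group that survives peracid, enolate, oxidant, light and silyl triflate. It also holds C10 and C24 in a chair with the isopropenyl group and the C23 chain both equatorial.

**Step 4**
Reactants: 5 silylene-protected diene
Product: 7 silylene-protected C21 aldehyde, via epoxide 6 (not isolated)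
Conditions: 3-ClC6H4CO3H (1.05 equiv), NaHCO3, CH2Cl2, 0 °C; then H5IO6, THF/H2O, 0 °C
Reagents that add atoms: 3-chloroperbenzoic acid, OOC(=O)c1cccc(Cl)c1
Why: Prilezhaev epoxidation is much faster at the electron-rich trisubstituted alkene than at the hindered, inductively deactivated isopropenyl group. Periodic acid then hydrolyses and cleaves the epoxide (glycol cleavage) to the aldehyde and acetone.

**Step 5**
Reactants: 7 silylene-protected C21 aldehyde; 8 3-hydroxy-3-methylbutan-2-one
Product: 9 β-hydroxy ketone (C21 carbinol epimers)
Conditions: 8, LiN(i-Pr)2 (2.1 equiv per 8), THF, −78 °C; then 7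
Reagents that add atoms: none
Why: Aldol addition of the alkoxide enolate (dianion) of 8, which can enolise only at its methyl group, to the unhindered aldehyde. The C21 carbinol configuration is irrelevant because it is oxidised next.

**Step 6**
Reactants: 9 β-hydroxy ketone
Product: 11 5-alkenyl-2,2-dimethylfuran-3(2H)-one, via 1,3-diketone 10 (not isolated)
Conditions: Dess–Martin periodinane, NaHCO3, CH2Cl2, rt; filter; then TsOH·H2O (10 mol%), CH2Cl2, rt
Reagents that add atoms: none
Why: Oxidation gives the enolised 1,3-diketone; acid-catalysed addition of the tertiary hydroxyl to the C21 carbonyl and loss of water (cyclodehydration) is the standard entry to 5-alkyl-2,2-dimethyl-3(2H)-furanones.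

**Step 7**
Reactants: 11 5-alkenyl-2,2-dimethylfuran-3(2H)-one
Product: 12 tetracyclic cyclobutane photoadduct
Conditions: hν (350 nm lamps, Pyrex), degassed MeCN, 0.01 M, 10 °C
Reagents that add atoms: none
Why: Irradiation gives the furanone triplet, which adds to the tethered alkene stepwise through a 1,4-biradical; this is the intramolecular enone–alkene [2+2] photocycloaddition known for 5-alkenyl-3(2H)-furanones and other cyclic enones. Ring C closes first by 6-exo attack of C21 on C11 and the cyclobutane then closes by recombination of the C13 and C14 radicals (4-exo), so the fused adduct forms; the crossed mode would need a seven-membered first closure, which the four-atom tether disfavours. C11 is controlled by C10 and C24: the silylene ring holds C9 and O26 equatorial on a chair-like ring C and so defines its two faces. At C21 the CMe2–O20 side of the furanone is the bulky side and takes the pseudo-equatorial sector, so C14 is pseudo-axial. Because a cyclobutane can only be cis-fused to the six-membered ring, C13 must then be pseudo-equatorial and the C11 methyl axial, cis to O20 and to C9. C21 and C14 follow from C11 through the obligatory cis fusion of the four-membered ring to both ring C and the furanone ring. The step needs fused-over-crossed regioselectivity and one alkene face; the tether length secures the first, and the locked chair together with the gem-dimethyl-flanked oxygen secures the second.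

**Step 8**
Reactants: 12 tetracyclic cyclobutane photoadduct
Product: 14 silylene-protected trans-fused oxepanone, via trimethylsilyl enol ether 13 (not isolated)
Conditions: Me3SiOTf (1.2 equiv), Et3SiH (3 equiv), CH2Cl2, −78 → −30 °C; then aq. NaHCO3; K2CO3, MeOH, 0 °C
Reagents that add atoms: none
Why: Proposed new method: silylation of the C15 carbonyl makes C14–C21 the breaking bond of a push–pull cyclobutane (O20 donor, silyloxycarbenium acceptor); heterolysis releases the ring strain and gives a C21 oxocarbenium ion and the C14=C15 silyl enol ether inside the new seven-membered ring, and Et3SiH delivers hydride to C21 axially, anti to the axial C11 methyl, which gives the trans fusion; the closest known reaction types are the Lewis-acid opening of alkoxy-substituted donor–acceptor cyclobutanes to 1,4-zwitterions and the silane/silyl triflate reduction of cyclic oxocarbenium ions used in reductive oxepane formation.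

**Step 9**
Reactants: 14 silylene-protected trans-fused oxepanone
Product: 15 C9,C24-diol
Conditions: HF·pyridine, pyridine, THF, 0 °C → rt
Reagents that add atoms: none
Why: Fluoride cleaves both Si–O bonds of the silylene (desilylation); the ketone, the ring ether and the tertiary alcohol are inert to buffered HF.

**Step 10**
Reactants: 15 C9,C24-diol
Product: 16 C9 iodide
Conditions: I2, PPh3, imidazole, CH2Cl2, 0 °C → rt
Reagents that add atoms: iodine, II
Why: Appel-type iodination converts only the primary alcohol (SN2 at C9); the tertiary alcohol does not react, and the neutral medium avoids alkoxide-driven fragmentation of the 1,3-hydroxy iodide.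

**Step 11**
Reactants: 16 C9 iodide
Product: 17 C24 triethylsilyl ether of the iodide
Conditions: Et3SiOTf, 2,6-lutidine, CH2Cl2, −78 °C
Reagents that add atoms: triethylsilyl trifluoromethanesulfonate, CC[Si](CC)(CC)OS(=O)(=O)C(F)(F)F
Why: Silyl triflate silylation of the hindered tertiary alcohol at a temperature at which the ketone is not converted to an enol silane; it masks the O–H that would protonate the neighbouring C9–zinc bond.

**Step 12**
Reactants: 18 4,4-dimethylcyclohex-2-en-1-one; 19 isoprene
Product: 20 cis-fused octalone (C32 ketone and C2=C3 alkene; H5 and H6 cis)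
Conditions: oxazaborolidinium triflimide from (S)-α,α-diphenylprolinol, o-tolylboroxine and HNTf2 (20 mol%), 19 (5 equiv), CH2Cl2, −20 → 4 °C
Reagents that add atoms: none
Why: Diels–Alder reaction catalysed by a chiral cationic oxazaborolidine, a known catalyst class for 2-cycloalkenones with simple dienes. The diene methyl directs its neighbouring terminus to the β-carbon (para adduct, C6–C7 and C4–C5), suprafacial addition to the ring alkene gives the cis fusion, and the catalyst shields one enone face and so sets C5 and C6 absolutely; the antipodal catalyst is equally available if the sense proves opposite.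

**Step 13**
Reactants: 20 cis-fused octalone
Product: 21 C7 allylic alcohol
Conditions: SeO2 (0.5 equiv), t-BuOOH (3 equiv), CH2Cl2, rt
Reagents that add atoms: selenium dioxide, O=[Se]=O; tert-butyl hydroperoxide, CC(C)(C)OO
Why: Selenium dioxide allylic hydroxylation (ene reaction, then [2,3]-sigmatropic shift) attacks the ring CH2 on the more substituted alkene carbon, as in 1-methylcyclohexenes. The peroxide-recycled, room-temperature conditions are mild enough to leave C5, α to the ketone, unepimerised.

**Step 14**
Reactants: 21 C7 allylic alcohol
Product: 22 C32 exo-methylene allylic alcohol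
Conditions: Cp2TiMe2 (3 equiv), toluene/THF, 65 °C
Reagents that add atoms: dimethyltitanocene, C[Ti](C)(C1C=CC=C1)C1C=CC=C1
Why: Petasis methylenation of the only ketone under non-basic conditions; C5 is then no longer α to a carbonyl and the cis fusion is fixed, while the free hydroxyl only consumes reagent.

**Step 15**
Reactants: 22 C32 exo-methylene allylic alcohol
Product: 23 C7 enone with C32 exo-methylene
Conditions: Dess–Martin periodinane, NaHCO3, CH2Cl2, rt
Reagents that add atoms: none
Why: Oxidation of the allylic alcohol to the enone, which also deactivates the ring alkene toward the electrophilic oxidant of the next step.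

**Step 16**
Reactants: 23 C7 enone with C32 exo-methylene
Product: 24 C32 spiro-epoxide
Conditions: dimethyldioxirane, acetone/CH2Cl2, −20 → 0 °C
Reagents that add atoms: dimethyldioxirane, CC1(C)OO1
Why: The dioxirane epoxidises the electron-rich 1,1-disubstituted alkene far faster than the enone. Attack from the equatorial face of ring B, anti to the axial C7, puts the oxygen equatorial and the CH2 axial, which is the C32 configuration of the target.

**Step 17**
Reactants: 24 C32 spiro-epoxide
Product: 26 cis-fused C32-hydroxy C7 decalone, via lithium enolate 25 (not isolated)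
Conditions: LiBH(s-Bu)3 (1.1 equiv), THF, −78 °C; then LiEt3BH (3 equiv), −78 → 0 °C; aq. NH4Cl
Reagents that add atoms: none
Why: Conjugate reduction of the α-methyl enone gives the lithium enolate, which masks C7 while the trialkylborohydride opens the epoxide at its CH2 carbon (SN2) to the tertiary alkoxide. Protonation of the enolate from the face of H5 and H6 sets C2 with its methyl equatorial, cis to C27 and C32.

**Step 18**
Reactants: 26 cis-fused C32-hydroxy C7 decalone
Product: 27 (E)-bromomethylene decalin
Conditions: Ph3P(CH2Br)Br (4 equiv), NaN(SiMe3)2 (3.9 equiv), THF, −78 °C; then 26, −78 °C → rt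
Reagents that add atoms: (bromomethyl)triphenylphosphonium bromide, BrC[P+](c1ccccc1)(c1ccccc1)c1ccccc1.[Br-]
Why: Wittig olefination with (bromomethylene)triphenylphosphorane, which with ring-fused cyclohexanones places the bromine away from the more hindered α-carbon; here that is C6, flanked by the quaternary C27, so the bromine ends cis to C2. A pre-formed ylide without excess base limits enolisation at C2 and C6, and the tertiary alkoxide only costs one equivalent.

**Step 19**
Reactants: 17 C24 triethylsilyl ether of the iodide; 27 (E)-bromomethylene decalin
Product: 29 C24 triethylsilyl ether of the target, via alkylzinc iodide 28 (not isolated)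
Conditions: 17, Zn dust (activated with BrCH2CH2Br and Me3SiCl), LiCl, THF, 40 °C; then 27 (0.8 equiv), Pd(OAc)2 (5 mol%), SPhos (10 mol%), THF, 25 → 45 °C
Reagents that add atoms: none
Why: Direct zinc insertion into the primary iodide tolerates the ketone. Negishi coupling of the alkylzinc with the alkenyl bromide retains the alkene geometry and, with slow addition, tolerates the free tertiary hydroxyl of 27.

**Step 20**
Reactants: 29 C24 triethylsilyl ether of the target
Product: 30 target CNP0232921.1
Conditions: HF·pyridine, pyridine, THF, 0 °C → rt
Reagents that add atoms: none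
Why: Fluoride desilylation of the tertiary silyl ether under buffered conditions that leave the two tertiary alcohols, the ketone and the trisubstituted alkene untouched.

## Compound list

1 | geraniol | CC(C)=CCC/C(C)=C/CO | starting material
2 | (2S,3S)-2,3-epoxygeraniol | OC[C@@H]1O[C@@]1(C)CCC=C(C)C | intermediate
3 | isopropenylmagnesium bromide | C=C(C)[Mg]Br | starting material
4 | (2R,3S)-3,7-dimethyl-2-(prop-1-en-2-yl)oct-6-ene-1,3-diol | OC[C@@H](C(C)=C)[C@@](C)(O)CCC=C(C)C | intermediate
5 | (4S,5R)-di-tert-butylsilylene ether of 4 (isopropenyl and C23 chain trans) | C=C(C)[C@@H]1CO[Si](C(C)(C)C)(C(C)(C)C)O[C@@]1(C)CCC=C(C)C | intermediate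
6 | terminal epoxide of 5 (epoxide epimers) | C=C(C)[C@@H]1CO[Si](C(C)(C)C)(C(C)(C)C)O[C@@]1(C)CCC2OC2(C)C | intermediate (not isolated)
7 | silylene-protected C21 aldehyde | C=C(C)[C@@H]1CO[Si](C(C)(C)C)(C(C)(C)C)O[C@@]1(C)CCC=O | intermediate
8 | 3-hydroxy-3-methylbutan-2-one | CC(=O)C(C)(C)O | starting material
9 | β-hydroxy ketone (C21 epimers) | C=C(C)[C@@H]1CO[Si](C(C)(C)C)(C(C)(C)C)O[C@@]1(C)CCC(O)CC(=O)C(C)(C)O | intermediate
10 | 1,3-diketone | C=C(C)[C@@H]1CO[Si](C(C)(C)C)(C(C)(C)C)O[C@@]1(C)CCC(=O)CC(=O)C(C)(C)O | intermediate (not isolated)
11 | 5-alkenyl-2,2-dimethylfuran-3(2H)-one (photo-precursor) | C=C(C)[C@@H]1CO[Si](C(C)(C)C)(C(C)(C)C)O[C@@]1(C)CCC2=CC(=O)C(C)(C)O2 | intermediate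
12 | cyclobutane photoadduct (cyclobutane cis-fused to ring C and to the furanone; C9, C11 methyl, C24 methyl and O20 on one face of ring C) | O1C[C@H]2[C@]3(C)C[C@H]4C(=O)C(C)(C)O[C@@]34CC[C@]2(C)O[Si]1(C(C)(C)C)C(C)(C)C | intermediate
13 | trimethylsilyl enol ether of 14 | O1C[C@H]2[C@]3(C)CC=C(O[Si](C)(C)C)C(C)(C)O[C@H]3CC[C@]2(C)O[Si]1(C(C)(C)C)C(C)(C)C | intermediate (not isolated)
14 | silylene-protected trans-fused oxepanone (H21 trans to C11 methyl) | O1C[C@H]2[C@]3(C)CCC(=O)C(C)(C)O[C@H]3CC[C@]2(C)O[Si]1(C(C)(C)C)C(C)(C)C | intermediate
15 | C9,C24-diol of the oxepanone | OC[C@H]1[C@]2(C)CCC(=O)C(C)(C)O[C@H]2CC[C@]1(C)O | intermediate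
16 | C9 iodide | IC[C@H]1[C@]2(C)CCC(=O)C(C)(C)O[C@H]2CC[C@]1(C)O | intermediate
17 | C9 iodide, C24 triethylsilyl ether | IC[C@H]1[C@]2(C)CCC(=O)C(C)(C)O[C@H]2CC[C@]1(C)O[Si](CC)(CC)CC | intermediate
18 | 4,4-dimethylcyclohex-2-en-1-one | CC1(C)CCC(=O)C=C1 | starting material
19 | isoprene | C=CC(C)=C | starting material
20 | cis-fused octalone (C32 ketone, C2=C3; H5/H6 cis) | CC1=CC[C@H]2[C@@H](C1)C(C)(C)CCC2=O | intermediate
21 | C7 allylic alcohol (OH cis to H6) | CC1=CC[C@H]2[C@@H]([C@H]1O)C(C)(C)CCC2=O | intermediate
22 | C32 exo-methylene allylic alcohol | CC1=CC[C@H]2[C@@H]([C@H]1O)C(C)(C)CCC2=C | intermediate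
23 | C7 enone with C32 exo-methylene | CC1=CC[C@H]2[C@@H](C1=O)C(C)(C)CCC2=C | intermediate
24 | C32 spiro-epoxide (oxygen anti to C7) | CC1=CC[C@H]2[C@@H](C1=O)C(C)(C)CC[C@@]23CO3 | intermediate
25 | lithium enolate of the epoxy ketone | [Li]OC1=C(C)CC[C@H]2[C@@H]1C(C)(C)CC[C@@]23CO3 | intermediate (not isolated)
26 | cis-fused C32-hydroxy C7 decalone (H2, H5, H6 cis; C32–OH on the face of H5) | C[C@@H]1CC[C@H]2[C@@H](C1=O)C(C)(C)CC[C@]2(C)O | intermediate
27 | (E)-bromomethylene decalin (Br cis to C2) | C[C@@H]1CC[C@H]2[C@@H](/C1=C/Br)C(C)(C)CC[C@]2(C)O | intermediate
28 | alkylzinc iodide from 17 | I[Zn]C[C@H]1[C@]2(C)CCC(=O)C(C)(C)O[C@H]2CC[C@]1(C)O[Si](CC)(CC)CC | intermediate (not isolated)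
29 | C24 triethylsilyl ether of the target | C[C@@H]1CC[C@H]2[C@@H](/C1=C/C[C@H]1[C@]3(C)CCC(=O)C(C)(C)O[C@H]3CC[C@]1(C)O[Si](CC)(CC)CC)C(C)(C)CC[C@]2(C)O | intermediate
30 | CNP0232921.1 | C[C@@H]1CC[C@H]2[C@@H](/C1=C/C[C@H]1[C@]3(C)CCC(=O)C(C)(C)O[C@H]3CC[C@]1(C)O)C(C)(C)CC[C@]2(C)O | target

## Step count and least certain steps

Total: 20 steps. Longest linear sequence: 13 steps (steps 1–11, 19, 20); the decalin branch (steps 12–18) has 7 steps.

**Step 8 (proposed new method).** The C14–C21 bond lies almost in the plane of the five-membered ring, so overlap with the O20 lone pair and the carbonyl π system is poor and heterolysis may be slow. The silane may then reduce the activated C15 carbonyl first, or the tertiary C24–O bond may ionise. The fallback uses known radical chemistry: photoadduct 12 is heated with Bu3SnH and AIBN in benzene. The O-stannyl ketyl at C15 opens the cyclobutane toward the tertiary, oxygen-stabilised C21 radical, which takes hydrogen from the stannane on the axial face, anti to the C11 methyl. Aqueous work-up of the tributylstannyl enolate F1 returns the route at 14.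

**Step 7 (key step).** Because C11 is fully substituted, C21 may bond to C13 first and give the crossed adduct, or the two faces of the alkene may be used without enough preference. The fallback moves the cycloaddition to the enolised diketone (de Mayo reaction). Aldol 9 is oxidised as in step 6 but without acid, and 10 is isolated and irradiated at 350 nm. The cyclobutanol F2 undergoes retro-aldol cleavage in the flask to the hydroxy 1,5-diketone F3, whose C21 is now a ring C ketone. Et3SiH and Me3SiOTf at −78 °C then close the oxepane by reductive etherification and the route is rejoined at 14. Here C21 is set by axial hydride delivery and only C11 depends on the cycloaddition.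

**Step 12.** The β-carbon of 18 sits next to a quaternary carbon, so turnover with the bulky cationic catalyst may be low, isoprene may polymerise, or the enantioselectivity may be insufficient. The fallback is resolution. The AlCl3-catalysed reaction of 18 and 19 gives racemic octalone F4; steps 13 and 14 give the racemic allylic alcohol F5 and the racemic exo-methylene alcohol F6. Esterification with (S)-2-methoxy-2-phenylacetic acid gives the diastereomeric esters F7 and F8, which are separated by chromatography. LiOH cleaves F7 and the route is rejoined at 22.

**Step 18.** The ylide may enolise the doubly α-branched ketone instead of adding, with epimerisation at C2 or C6 toward the trans-decalone, and the E selectivity may be incomplete. The fallback avoids a basic reagent at the ketone. Petasis methylenation of 26 gives the exo-methylene decalin F9, hydroboration–oxidation (BH3·THF; H2O2, NaOH) gives the primary alcohol F10, and Dess–Martin oxidation gives the aldehyde F11. KN(SiMe3)2 and PhNTf2 give the (E)-enol triflate F12, with the oxygen on the less hindered C2 side. Negishi coupling of F12 with 28 under the conditions of step 19 rejoins the route at 29.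

**Step 19.** Zinc insertion at the β-branched iodide may be slow, and the alkylzinc may be lost by protonation or homocoupling before transmetalation. The fallback needs no carbanion: iodide 16, with its free C24 hydroxyl, and bromide 27 are joined by nickel-catalysed reductive cross-electrophile coupling (NiBr2·glyme, 4,4′-di-tert-butyl-2,2′-bipyridine, Mn powder, NaI, DMPU, rt). The C9 radical is captured by the alkenylnickel species and the route is rejoined directly at 30, without 17, 28 and 29.

## Further compounds

F1 | step 8 | tributylstannyl enolate of 14 | O1C[C@H]2[C@]3(C)CC=C(O[Sn](CCCC)(CCCC)CCCC)C(C)(C)O[C@H]3CC[C@]2(C)O[Si]1(C(C)(C)C)C(C)(C)C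
F2 | step 7 | cyclobutanol photoadduct of enolised 10 | O1C[C@H]2[C@]3(C)CC(C(=O)C(C)(C)O)[C@]3(O)CC[C@]2(C)O[Si]1(C(C)(C)C)C(C)(C)C
F3 | step 7 | hydroxy 1,5-diketone (C21 ketone in ring C) | O1C[C@H]2[C@](C)(CCC(=O)C(C)(C)O)C(=O)CC[C@]2(C)O[Si]1(C(C)(C)C)C(C)(C)C
F4 | step 12 | racemic 20 | CC1=CC[C@H]2[C@@H](C1)C(C)(C)CCC2=O.CC1=CC[C@@H]2[C@H](C1)C(C)(C)CCC2=O
F5 | step 12 | racemic 21 | CC1=CC[C@H]2[C@@H]([C@H]1O)C(C)(C)CCC2=O.CC1=CC[C@@H]2[C@H]([C@@H]1O)C(C)(C)CCC2=O
F6 | step 12 | racemic 22 | CC1=CC[C@H]2[C@@H]([C@H]1O)C(C)(C)CCC2=C.CC1=CC[C@@H]2[C@H]([C@@H]1O)C(C)(C)CCC2=C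
F7 | step 12 | (S)-2-methoxy-2-phenylacetate of 22 | CO[C@@H](c1ccccc1)C(=O)O[C@H]1C(C)=CC[C@H]2[C@@H]1C(C)(C)CCC2=C
F8 | step 12 | (S)-2-methoxy-2-phenylacetate of the enantiomer of 22 | CO[C@@H](c1ccccc1)C(=O)O[C@@H]1C(C)=CC[C@@H]2[C@H]1C(C)(C)CCC2=C
F9 | step 18 | C7 exo-methylene decalin | C[C@@H]1CC[C@H]2[C@@H](C1=C)C(C)(C)CC[C@]2(C)O
F10 | step 18 | C8 primary alcohol (C7 epimers) | C[C@@H]1CC[C@H]2[C@@H](C1CO)C(C)(C)CC[C@]2(C)O
F11 | step 18 | C8 aldehyde (C7 epimers) | C[C@@H]1CC[C@H]2[C@@H](C1C=O)C(C)(C)CC[C@]2(C)O
F12 | step 18 | (E)-enol trifluoromethanesulfonate | C[C@@H]1CC[C@H]2[C@@H](/C1=C/OS(=O)(=O)C(F)(F)F)C(C)(C)CC[C@]2(C)O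
F0 | step 19 | none | none
A1 | alternative 1 | ten-membered C5,C32-epoxy C7 ketone | C[C@@H]1CC[C@@H]2O[C@@]2(C)CCC(C)(C)CC1=O
A2 | alternative 1 | cis-fused C32-hydroxy C7 decalone | C[C@@H]1CC[C@H]2[C@@H](C1=O)C(C)(C)CC[C@]2(C)O
A3 | alternative 2 | bis-epoxy farnesyl tert-butyl carbonate | CC(C)(C)OC(=O)OC/C=C(\C)CC[C@@H]1O[C@@]1(C)CC[C@@H]1OC1(C)C
A4 | alternative 2 | C15-hydroxy oxepane–cyclohexane cyclic carbonate | O=C1OC[C@H]2[C@]3(C)CC[C@H](O)C(C)(C)O[C@H]3CC[C@]2(C)O1
A5 | alternative 3 | 4-(tert-butyldimethylsilyloxy)-3-methylcyclohex-2-enone | CC1=CC(=O)CC[C@@H]1O[Si](C)(C)C(C)(C)C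
A6 | alternative 3 | lithium bis(4-methylpent-3-enyl)cuprate | [Li+].CC(C)=CCC[Cu-]CCC=C(C)C
A7 | alternative 3 | decalin C7 vinyl methyl carbonate | C[C@@H]1CC[C@H]2[C@@H](C1(C=C)OC(=O)OC)C(C)(C)CC[C@]2(C)O[Si](CC)(CC)CC
A8 | alternative 3 | C24 ketone carrying decalin, ring C and prenyl arm | C[C@@H]1CC[C@H]2[C@@H](/C1=C/C[C@H]1[C@](C)(CCC=C(C)C)[C@@H](O[Si](C)(C)C(C)(C)C)CCC1=O)C(C)(C)CC[C@]2(C)O[Si](CC)(CC)CC
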